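**Retrosynthetic overview**
- Feature: ring A carries oxygen on four adjacent carbons, C5, C6, C7 and C8. These map one-to-one onto the four ring carbons of a squarate ester. The remaining ring A bond, C4a=C8a, is the unsubstituted C5=C6 alkene of a 2-aryl-3-methoxy-4-pyranone (rings C and B).
- Ring A is cut at C5–C4a (retro 6-pi, then retro 4-pi) back to a 4-methoxy-4-(4-oxopyran-2-yl)cyclobutenone. It is cut at C8–C8a back to the C6-lithiated pyranone plus diisopropyl squarate.
- The oxygen pattern is set on the four-membered ring before heating: carbinol O-methylation gives 8-OMe, methanol exchange at the vinylogous ester carbon gives 7-OMe, the isopropyl kept on the alpha carbon becomes 6-OH, and the ketone becomes 5-OH.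
- Ring C comes from an aryl(3-bromofuran-2-yl)methanol by Achmatowicz ring expansion and acid hydrolysis. The bromine supplies the oxidation level that a plain furan lacks for a 3-hydroxy-4-pyranone.
- Order of rings: B (bought as the 4-O-methylgallate), then C, then A. One BCl3 step unmasks 6-, 3'- and 5'-OH.

Key step: step 11

Assumption: the sp3 stereocentres that arise on the way (furyl carbinol, pyranone hemiacetal, cyclobutenone C4) form as racemates or mixtures. Each becomes sp2 carbon later, and the target is achiral.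

**Step 1**
Reactants: 1 methyl 3,5-dihydroxy-4-methoxybenzoate
Product: 2 methyl 3,5-bis(benzyloxy)-4-methoxybenzoate
Conditions: BnBr (2.4 equiv), K2CO3, DMF, 60 °C
Reagents that add atoms: benzyl bromide BrCc1ccccc1
Why: Williamson ether synthesis on the two equivalent phenols gives benzyl ethers that tolerate hydride, lithium amides, peracid, hot dilute acid and the later thermolysis.

**Step 2**
Reactants: 2 methyl 3,5-bis(benzyloxy)-4-methoxybenzoate
Product: 3 [3,5-bis(benzyloxy)-4-methoxyphenyl]methanol
Conditions: LiAlH4, THF, 0 °C to rt; H2O quench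
Reagents that add atoms: none
Why: Hydride reduction of the benzoate goes cleanly to the benzylic alcohol, the aryl ethers are inert, and the unreliable direct ester-to-aldehyde reduction is avoided.

**Step 3**
Reactants: 3 [3,5-bis(benzyloxy)-4-methoxyphenyl]methanol
Product: 4 3,5-bis(benzyloxy)-4-methoxybenzaldehyde
Conditions: activated MnO2 (excess), CH2Cl2, rt
Reagents that add atoms: none
Why: Heterogeneous MnO2 oxidation is selective for benzylic alcohols and stops at the aldehyde.

**Step 4**
Reactants: 4 3,5-bis(benzyloxy)-4-methoxybenzaldehyde; 5 3-bromofuran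
Product: 7 rac-[3,5-bis(benzyloxy)-4-methoxyphenyl](3-bromofuran-2-yl)methanol, via 3-bromo-2-furyllithium 6 (not isolated)
Conditions: 5, LDA, THF, −78 °C; then 4, −78 °C; aq NH4Cl
Reagents that add atoms: none
Why: LDA deprotonates 3-bromofuran at C2, between the ring oxygen and the bromine, and the furyllithium undergoes 1,2-carbonyl addition to the aldehyde; the carbinol centre forms as a racemate, which does not matter because it becomes sp2 carbon C2 of the pyranone in step 6.

**Step 5**
Reactants: 7 rac-[3,5-bis(benzyloxy)-4-methoxyphenyl](3-bromofuran-2-yl)methanol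
Product: 8 2-[3,5-bis(benzyloxy)-4-methoxyphenyl]-4-bromo-6-hydroxy-2H-pyran-3(6H)-one (racemic anomer mixture)
Conditions: mCPBA (1.2 equiv), CH2Cl2, 0 °C to rt
Reagents that add atoms: 3-chloroperoxybenzoic acid OOC(=O)c1cccc(Cl)c1
Why: Achmatowicz rearrangement opens the furan oxidatively and re-closes it through the carbinol oxygen to the six-membered hemiacetal, a peracid is chosen over NBS so that the activated ring B is not brominated, and the new anomeric centre forms uncontrolled and is erased in step 6.

**Step 6**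
Reactants: 8 2-[3,5-bis(benzyloxy)-4-methoxyphenyl]-4-bromo-6-hydroxy-2H-pyran-3(6H)-one
Product: 9 2-[3,5-bis(benzyloxy)-4-methoxyphenyl]-3-hydroxy-4H-pyran-4-one
Conditions: 2 M aq H2SO4–1,4-dioxane (1:1), 90 °C
Reagents that add atoms: water O
Why: This is the known acid hydrolysis of 4-halo-6-hydroxy-2H-pyran-3(6H)-ones to 3-hydroxy-4-pyranones (enolisation towards C2, ionisation of the anomeric hydroxyl, hydrolytic replacement of the C4 bromine), the bromine carries the two-electron oxidation that a bromine-free Achmatowicz product would still need, and both stereocentres vanish.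

**Step 7**
Reactants: 9 2-[3,5-bis(benzyloxy)-4-methoxyphenyl]-3-hydroxy-4H-pyran-4-one
Product: 10 2-[3,5-bis(benzyloxy)-4-methoxyphenyl]-3-methoxy-4H-pyran-4-one
Conditions: MeI, K2CO3, acetone, reflux
Reagents that add atoms: iodomethane CI
Why: Williamson O-methylation of the acidic enolic 3-OH proceeds as for maltol-type pyranones and removes the only acidic proton before metalation.

**Step 8**
Reactants: 10 2-[3,5-bis(benzyloxy)-4-methoxyphenyl]-3-methoxy-4H-pyran-4-one; 11 diisopropyl squarate
Product: 13 rac-4-{6-[3,5-bis(benzyloxy)-4-methoxyphenyl]-5-methoxy-4-oxo-4H-pyran-2-yl}-4-hydroxy-2,3-diisopropoxycyclobut-2-en-1-one, via 6-lithiopyranone 12 (not isolated)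
Conditions: 2,2,6,6-tetramethylpiperidine, n-BuLi, THF, −78 °C; 10 added slowly, 20 min; 11, −78 °C; AcOH quench at −78 °C
Reagents that add atoms: none
Why: Deprotonative lithiation takes the C–H next to the ring heteroatom, as it does at C2 of chromones and 4-pyridones and at C6 of uracils; slow addition of 10 to excess hindered amide keeps the lithio species away from unreacted pyranone; and the organolithium adds 1,2 to one of the two equivalent squarate carbonyls to give the C4 carbinol as a racemate that is lost again in step 11.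

**Step 9**
Reactants: 13 rac-4-{6-[3,5-bis(benzyloxy)-4-methoxyphenyl]-5-methoxy-4-oxo-4H-pyran-2-yl}-4-hydroxy-2,3-diisopropoxycyclobut-2-en-1-one
Product: 14 rac-4-{6-[3,5-bis(benzyloxy)-4-methoxyphenyl]-5-methoxy-4-oxo-4H-pyran-2-yl}-2,3-diisopropoxy-4-methoxycyclobut-2-en-1-one
Conditions: MeI (10 equiv), Ag2O (3 equiv), 4 Å MS, MeCN, rt, dark
Reagents that add atoms: iodomethane CI
Why: Purdie methylation caps tertiary squarate carbinols under neutral conditions, so no strong base meets the hydroxycyclobutenone, and iodomethane, unlike methyl triflate, does not alkylate the pyranone carbonyl oxygen.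

**Step 10**
Reactants: 14 rac-4-{6-[3,5-bis(benzyloxy)-4-methoxyphenyl]-5-methoxy-4-oxo-4H-pyran-2-yl}-2,3-diisopropoxy-4-methoxycyclobut-2-en-1-one
Product: 15 rac-4-{6-[3,5-bis(benzyloxy)-4-methoxyphenyl]-5-methoxy-4-oxo-4H-pyran-2-yl}-2-isopropoxy-3,4-dimethoxycyclobut-2-en-1-one
Conditions: NaOMe (0.2 equiv), MeOH–THF (4:1), −20 to 0 °C; AcOH quench
Reagents that add atoms: methanol CO
Why: Vinylogous transesterification by addition–elimination takes place only at C3, the beta carbon of the enone, because the C2 isopropoxy group sits on the alpha carbon and has no such path; solvent methanol drives the exchange, and low temperature with catalytic base holds back attack at the ring carbonyl.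

**Step 11**
Reactants: 15 rac-4-{6-[3,5-bis(benzyloxy)-4-methoxyphenyl]-5-methoxy-4-oxo-4H-pyran-2-yl}-2-isopropoxy-3,4-dimethoxycyclobut-2-en-1-one
Product: 18 3',5'-bis(benzyloxy)-5-hydroxy-6-isopropoxy-3,7,8,4'-tetramethoxyflavone, via dienylketene 16 (not isolated), via 4aH-chromene-4,5-dione tautomer 17 (not isolated)
Conditions: degassed p-xylene (0.01 M), reflux (138 °C), Ar
Reagents that add atoms: none
Why: Thermal conrotatory 4-pi opening cleaves the C1–C4 bond of the cyclobutenone to dienylketene 16, with the 4-methoxy donor turning outward and the electron-poor pyranonyl group inward, so that the pyranone C5=C6 bond lies next to the ketene. Disrotatory 6-pi electrocyclisation (ketene C=C, C3=C4, pyranone C6=C5) then joins the ketene carbon to pyranone C5, which is the new C5–C4a bond and closes ring A as a six-membered carbocycle in 17. Enolisation of 17, whose C4a–H lies between two carbonyl groups, gives the aromatic hydrogen-bonded 5-phenol and removes the only transient stereocentre, and the stereocentre of 15 is already lost on ring opening, so no stereocontrol is needed. The closest known reaction type is the Moore rearrangement of 4-aryl-, 4-heteroaryl- and 4-alkenyl-4-alkoxycyclobutenones to hydroquinone monoethers; the weakly aromatic pyranone should fall between the furyl and alkenyl cases, and polarity is matched because C5 is the nucleophilic end of the O1–C6=C5 enol ether. Regiochemistry is fixed by the substrate, since the other neighbour of the attachment carbon is the ring oxygen and only C5 can close, and each cyclobutenone carbon has one destination (C4-OMe to C8, C3-OMe to C7, C2-OiPr to C6, C1=O to 5-OH). A ketene formed with the pyranonyl group outward cannot cyclise and returns to 15 by reclosure, so the material drains through the productive isomer.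

**Step 12**
Reactants: 18 3',5'-bis(benzyloxy)-5-hydroxy-6-isopropoxy-3,7,8,4'-tetramethoxyflavone
Product: 19 5,6,3',5'-tetrahydroxy-3,7,8,4'-tetramethoxyflavone
Conditions: BCl3 (1 M in CH2Cl2, 8 equiv), pentamethylbenzene (6 equiv), CH2Cl2, −78 to 0 °C; then H2O
Reagents that add atoms: none
Why: Lewis-acid ether cleavage with BCl3 ionises benzyl and isopropyl aryl ethers much faster than it demethylates (benzyl cations are taken up by pentamethylbenzene in a Friedel–Crafts alkylation, isopropyl leaves as the chloride), the boron chelate between 5-O and the C4 carbonyl keeps the reagent away from 3-OMe, and staying at or below 0 °C protects the flanked 7-, 8- and 4'-methyl ethers.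

**Compound list**
1 | methyl 3,5-dihydroxy-4-methoxybenzoate | COC(=O)c1cc(O)c(OC)c(O)c1 | starting material
2 | methyl 3,5-bis(benzyloxy)-4-methoxybenzoate | COC(=O)c1cc(OCc2ccccc2)c(OC)c(OCc2ccccc2)c1 | intermediate
3 | [3,5-bis(benzyloxy)-4-methoxyphenyl]methanol | OCc1cc(OCc2ccccc2)c(OC)c(OCc2ccccc2)c1 | intermediate
4 | 3,5-bis(benzyloxy)-4-methoxybenzaldehyde | O=Cc1cc(OCc2ccccc2)c(OC)c(OCc2ccccc2)c1 | intermediate
5 | 3-bromofuran | Brc1ccoc1 | starting material
6 | 3-bromo-2-furyllithium (not isolated) | [Li]c1occc1Br | intermediate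
7 | rac-[3,5-bis(benzyloxy)-4-methoxyphenyl](3-bromofuran-2-yl)methanol | OC(c1occc1Br)c1cc(OCc2ccccc2)c(OC)c(OCc2ccccc2)c1 | intermediate
8 | 2-[3,5-bis(benzyloxy)-4-methoxyphenyl]-4-bromo-6-hydroxy-2H-pyran-3(6H)-one (racemic, anomer mixture) | O=C1C(Br)=CC(O)OC1c1cc(OCc2ccccc2)c(OC)c(OCc2ccccc2)c1 | intermediate
9 | 2-[3,5-bis(benzyloxy)-4-methoxyphenyl]-3-hydroxy-4H-pyran-4-one | O=c1ccoc(-c2cc(OCc3ccccc3)c(OC)c(OCc3ccccc3)c2)c1O | intermediate
10 | 2-[3,5-bis(benzyloxy)-4-methoxyphenyl]-3-methoxy-4H-pyran-4-one | COc1c(-c2cc(OCc3ccccc3)c(OC)c(OCc3ccccc3)c2)occc1=O | intermediate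
11 | diisopropyl squarate (3,4-diisopropoxycyclobut-3-ene-1,2-dione) | CC(C)OC1=C(OC(C)C)C(=O)C1=O | starting material
12 | 2-[3,5-bis(benzyloxy)-4-methoxyphenyl]-6-lithio-3-methoxy-4H-pyran-4-one (not isolated) | [Li]c1cc(=O)c(OC)c(-c2cc(OCc3ccccc3)c(OC)c(OCc3ccccc3)c2)o1 | intermediate
13 | rac-4-{6-[3,5-bis(benzyloxy)-4-methoxyphenyl]-5-methoxy-4-oxo-4H-pyran-2-yl}-4-hydroxy-2,3-diisopropoxycyclobut-2-en-1-one | CC(C)OC1=C(OC(C)C)C(O)(C1=O)c1cc(=O)c(OC)c(o1)-c1cc(OCc2ccccc2)c(OC)c(OCc2ccccc2)c1 | intermediate
14 | rac-4-{6-[3,5-bis(benzyloxy)-4-methoxyphenyl]-5-methoxy-4-oxo-4H-pyran-2-yl}-2,3-diisopropoxy-4-methoxycyclobut-2-en-1-one | CC(C)OC1=C(OC(C)C)C(OC)(C1=O)c1cc(=O)c(OC)c(o1)-c1cc(OCc2ccccc2)c(OC)c(OCc2ccccc2)c1 | intermediate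
15 | rac-4-{6-[3,5-bis(benzyloxy)-4-methoxyphenyl]-5-methoxy-4-oxo-4H-pyran-2-yl}-2-isopropoxy-3,4-dimethoxycyclobut-2-en-1-one | CC(C)OC1=C(OC)C(OC)(C1=O)c1cc(=O)c(OC)c(o1)-c1cc(OCc2ccccc2)c(OC)c(OCc2ccccc2)c1 | intermediate
16 | (3Z)-4-{6-[3,5-bis(benzyloxy)-4-methoxyphenyl]-5-methoxy-4-oxo-4H-pyran-2-yl}-2-isopropoxy-3,4-dimethoxybuta-1,3-dien-1-one (not isolated) | O=C=C(OC(C)C)/C(OC)=C(OC)\c1cc(=O)c(OC)c(o1)-c1cc(OCc2ccccc2)c(OC)c(OCc2ccccc2)c1 | intermediate
17 | rac-2-[3,5-bis(benzyloxy)-4-methoxyphenyl]-6-isopropoxy-3,7,8-trimethoxy-4aH-chromene-4,5-dione (not isolated) | O=C1C(OC(C)C)=C(OC)C(OC)=C2OC(-c3cc(OCc4ccccc4)c(OC)c(OCc4ccccc4)c3)=C(OC)C(=O)C12 | intermediate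
18 | 3',5'-bis(benzyloxy)-5-hydroxy-6-isopropoxy-3,7,8,4'-tetramethoxyflavone | COc1c(OCc2ccccc2)cc(-c2oc3c(OC)c(OC)c(OC(C)C)c(O)c3c(=O)c2OC)cc1OCc1ccccc1 | intermediate
19 | 5,6,3',5'-tetrahydroxy-3,7,8,4'-tetramethoxyflavone | COc1c(O)cc(-c2oc3c(OC)c(OC)c(O)c(O)c3c(=O)c2OC)cc1O | target

**Step count and risks**
Total steps: 12. Longest linear sequence: 12 steps (1 to 19). Compounds 5 and 11 enter as bought reagents.

**Step 11.**
- What may go wrong: the 6-pi closure onto the cross-conjugated pyranone alkene may be slow. The ketene would then only reclose, oligomerise or be consumed by adventitious nucleophiles.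
- Fallback, ionic and stepwise, from 15 back to 18: 15 is heated in toluene–methanol in a sealed tube at 110 °C. Ketene 16 is intercepted by alcoholysis as racemic methyl (3Z)-4-{6-[3,5-bis(benzyloxy)-4-methoxyphenyl]-5-methoxy-4-oxo-4H-pyran-2-yl}-2-isopropoxy-3,4-dimethoxybut-3-enoate F1.
- KOt-Bu in THF (or NaOMe in hot MeOH) then generates the anion that is delocalised into the pyranone. Its C5 attacks the cis-disposed ester in a Dieckmann-type condensation, methoxide leaves, and enolisation gives 18.

**Step 8.**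
- What may go wrong: deprotonation may compete at C5 and be followed by ring opening through beta-elimination. The lithio species may also add to pyranone that is still neutral.
- Fallback, an isolable halide and halogen–metal exchange, from 10 back to 13: lithium 2,2,6,6-tetramethylpiperidide is added at −78 °C to a premixed THF solution of 10 and ZnCl2·2LiCl. The carbanion is trapped at once as the pyran-6-ylzinc chloride F2.
- Iodolysis with I2 gives 2-[3,5-bis(benzyloxy)-4-methoxyphenyl]-6-iodo-3-methoxy-4H-pyran-4-one F3, whose regiochemistry can be checked before it is committed.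
- Iodine–magnesium exchange with iPrMgCl·LiCl at −78 °C gives the pyran-6-ylmagnesium chloride F4. This adds to 11 and, after an AcOH quench, gives 13.

**Step 10.**
- What may go wrong: methoxide may attack the ring carbonyl. Strain-driven cleavage of the C1–C4 bond (retro-Claisen type) would follow, helped by the fact that the departing carbanion is a vinylogous enolate of the pyranone.
- Fallback, from 10 back to 15, bypassing 13 and 14: the oxygen pattern is set on the four-membered ring before the pyranone is attached. Commercial dimethyl squarate is acetalised at one carbonyl with MeOSiMe3 and catalytic TMSOTf in CH2Cl2 to 2,3,4,4-tetramethoxycyclobut-2-en-1-one F5.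
- Catalytic NaOi-Pr in i-PrOH exchanges its single vinylogous ester methoxy group to give 3-isopropoxy-2,4,4-trimethoxycyclobut-2-en-1-one F6. In this substrate ring cleavage would need an unstabilised carbanion.
- Compound 12, made from 10 as in step 8, adds to the only carbonyl of F6 to give the racemic carbinol 2-[3,5-bis(benzyloxy)-4-methoxyphenyl]-6-(1-hydroxy-3-isopropoxy-2,4,4-trimethoxycyclobut-2-en-1-yl)-3-methoxy-4H-pyran-4-one F7.
- MeI and Ag2O give its methyl ether F8. Brief treatment with dilute aqueous oxalic acid in THF at 0 °C hydrolyses the acetal to 15.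
- The acetal ionises in preference to the tertiary ether because its cation carries two oxygen donors. Water capture at either end of that cation leads to the same constitution.

**Further compounds**
F1 | step 11 | rac-methyl (3Z)-4-{6-[3,5-bis(benzyloxy)-4-methoxyphenyl]-5-methoxy-4-oxo-4H-pyran-2-yl}-2-isopropoxy-3,4-dimethoxybut-3-enoate | COC(=O)C(OC(C)C)/C(OC)=C(OC)\c1cc(=O)c(OC)c(o1)-c1cc(OCc2ccccc2)c(OC)c(OCc2ccccc2)c1
F2 | step 8 | chloro{6-[3,5-bis(benzyloxy)-4-methoxyphenyl]-5-methoxy-4-oxo-4H-pyran-2-yl}zinc | Cl[Zn]c1cc(=O)c(OC)c(-c2cc(OCc3ccccc3)c(OC)c(OCc3ccccc3)c2)o1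
F3 | step 8 | 2-[3,5-bis(benzyloxy)-4-methoxyphenyl]-6-iodo-3-methoxy-4H-pyran-4-one | Ic1cc(=O)c(OC)c(-c2cc(OCc3ccccc3)c(OC)c(OCc3ccccc3)c2)o1
F4 | step 8 | chloro{6-[3,5-bis(benzyloxy)-4-methoxyphenyl]-5-methoxy-4-oxo-4H-pyran-2-yl}magnesium | Cl[Mg]c1cc(=O)c(OC)c(-c2cc(OCc3ccccc3)c(OC)c(OCc3ccccc3)c2)o1
F5 | step 10 | 2,3,4,4-tetramethoxycyclobut-2-en-1-one | COC1=C(OC)C(OC)(OC)C1=O
F6 | step 10 | 3-isopropoxy-2,4,4-trimethoxycyclobut-2-en-1-one | COC1=C(OC(C)C)C(OC)(OC)C1=O
F7 | step 10 | rac-2-[3,5-bis(benzyloxy)-4-methoxyphenyl]-6-(1-hydroxy-3-isopropoxy-2,4,4-trimethoxycyclobut-2-en-1-yl)-3-methoxy-4H-pyran-4-one | COC1=C(OC(C)C)C(OC)(OC)C1(O)c1cc(=O)c(OC)c(o1)-c1cc(OCc2ccccc2)c(OC)c(OCc2ccccc2)c1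
F8 | step 10 | rac-2-[3,5-bis(benzyloxy)-4-methoxyphenyl]-6-(3-isopropoxy-1,2,4,4-tetramethoxycyclobut-2-en-1-yl)-3-methoxy-4H-pyran-4-one | COC1=C(OC(C)C)C(OC)(OC)C1(OC)c1cc(=O)c(OC)c(o1)-c1cc(OCc2ccccc2)c(OC)c(OCc2ccccc2)c1
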